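## The problem

Locants follow eudesmane numbering. Ring A is C1–C2–C3–C4–C5–C10 and ring B is C5–C6–C7–C8–C9–C10. C14 is the methyl on C10, C15 the methyl on C4, C11–C13 the hydroxyisopropyl group on C7, and C1' the benzylic carbon.

- The target 22 is a trans-fused eudesmane-4,11-diol of the enantiomeric series (5S,7S,10R). Its C1 carries, equatorially, a carbon C1' that bears an isobutyl group and a 3,5-diformylphloroglucinol ring.
- The hardest part is the contiguous array C1'(S)–C1(R)–C10(R, quaternary)–C5(S). The C1'–C1 bond joins a neopentyl-type ring carbon to a carbon flanked by a 2,6-dioxygenated arene. C1' lies outside the rings, so only allylic strain against C1 and C10 can control it.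
- C7 can control C5 and C10 through its equatorial preference, and these can control C1 and C4. A reagent that meets a finished decalin, however, comes from the face opposite to C14. That gives an axial C1–C1' bond and an equatorial C4 hydroxyl, whereas 22 has the C1 substituent equatorial and the C4 hydroxyl axial and cis to C14.
- The two tertiary alcohols do not survive strong Brønsted or Lewis acids. The formylated phloroglucinol does not survive hydride, organometallic or oxidising reagents. The order of events at the end is therefore narrow.
- The enabling feature is that C1' is benzylic to an arene with three donor oxygens and, once the C1–C10 bond of ring A is drawn as an alkene, also allylic. The triad C1'–C1–C10 is thus the retron of an aryl-stabilised allyl cation.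
- Ring A, with its C4 carbinol read as a hydrated C3=C4 alkene, is a cyclohexene that contains this very C1–C10 bond. The remaining carbons C1 and C5–C13 are limonene opened at its ring double bond.

## Retrosynthesis

**22 ⇒ 21 ⇒ 19.** The three phenols are masked as methyl ethers and the two aryl–CHO bonds are cut back to aryl–Br.
- The arene must be a strong donor in the key step and must carry no aldehyde while hydride and organolithium reagents are in use, so formylation comes late.
- In 21 every methoxy group is ortho to a formyl group. Each phenoxide is then a good leaving group for SN2 demethylation by thiolate under basic conditions, which tertiary alcohols tolerate and boron halides would not allow.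
- The forward reactions must exchange two bromines at once and remove three methyl groups.

**19 ⇒ 17 ⇒ 16.** The C4–O, C11–O and both aryl–Br bonds are cut.
- All four sites of 16 are π nucleophiles that answer to one electrophile, so one treatment with NBS in water serves all of them.
- A cut at C4–C15 (ketone plus methyl nucleophile) would also give the axial alcohol, but it needs a C4 carbonyl that the diene of the key step cannot supply cheaply.
- The forward reaction must deliver water to C4 anti to a bromonium ion on the open face, which is the trans-diaxial and Markovnikov mode at once. The alkyl bromides must then be removed without touching the aryl bromides.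

**16 ⇒ 15 ⇒ 14 ⇒ 13 (key step).** The C5–C10, C1–C2 and C1'–H bonds are cut.
- The neighbouring cut C1'–C1 would ask for an intermolecular bond between two crowded carbons. A cycloaddition that makes ring B the cyclohexene would leave the dienophile unactivated.
- The chosen cut makes both crowded bonds of C1' (to arene and to isobutyl) on an open chain and lets ring closure build the congestion.
- The precursor 13 is acyclic with one relevant stereocentre (C7). The product 16 is bicyclic with five.
- The forward reaction must ionise 13 selectively, close rings A and B by a cationic [4+2] reaction, and end with a face-selective hydride transfer to C1'.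

**13 ⇒ 10 + 11.** The aryl–C1' bond is cut.
- Adding the aryllithium 12 to a dialkyl-type enone is preferred to adding an alkenyl metal to a 2,6-disubstituted aryl ketone, whose carbonyl group is shielded on both faces.
- The arene 11 is bought. The carbinol configuration is irrelevant.

**10 ⇒ 7 + 8.** The C1–C1' and C10–C14 bonds are cut.
- Olefination of a methyl ketone would give E/Z mixtures at C1=C10. Syn carbometalation of the alkyne 7 through the alane 9 fixes the E geometry that places C1' cis to C14.
- All five carbons of the side chain come from 8.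

**7 ⇒ 5 ⇒ 4 ⇒ 3.** The C4=C5 and C2=C3 double bonds are cut, and the alkyne is traced to the methyl ketone through 6.
- The aldehyde of 3 is addressed twice in the presence of the ketone, so no protecting group is needed.
- The forward reactions must be chemoselective for aldehyde over ketone and E-selective at C4=C5.

**3 ⇒ 2 ⇒ 1.** The ring double bond of limonene is restored.
- (S)-Limonene 1 supplies ten carbons, the only stereocentre that must be bought (C7), and two differentiated termini on cleavage.

## Roads not taken

**Alternative 1:** (the most obvious) cut C1'–C1 on the finished decalin.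
- The forward key step is a Michael-type or hetero-Diels–Alder addition of the enol silane A2 of the complete decalin to the o-quinone methide A1, which carries the isobutyl and both formyl groups. It gives the C2 ketone A3.
- C1 is a neopentyl position, and enolisation of a 2-ketone prefers C3. Attack anti to C14 makes the axial bond, so that epimerisation is needed.
- C1' is formed in an open transition state without a controlling element. The C2 oxygen must then be removed beside phenols and aldehydes.
- Building A2 by a Robinson-type annulation alone costs about as many steps as the whole way to 16.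

**Alternative 2:** cut C1'–C1, C5–C10 and C4–O at once, as in the likely biogenesis.
- The forward key step is attack of the ten-membered dienol A4 on A1, transannular closure, and capture of the C4 cation by water.
- Anti addition across the E-configured C4=C5 bond in the chair–chair conformer puts the incoming oxygen equatorial. The product would be A5, the C4 epimer of 22.
- A4 in the required enantiomeric series must be made by a long medium-ring synthesis and is prone to Cope rearrangement. The face of A1 is not controlled.
- The chosen plan keeps the idea of a cation that closes the C5–C10 bond, but it decouples C4 and needs no medium ring.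

**Alternative 3:** cut C5–C10 and C1–C2 by a neutral, Lewis acid promoted intramolecular Diels–Alder reaction of the trienal A6 to the bicyclic aldehyde A7, then build C1' by two additions.
- Compound 12 adds to A7 to give carbinol A8. Ionisation and capture by an isobutyl nucleophile follow.
- The same A1,3 analysis as in step 8 applies: the nucleophile comes anti to C10. Since it is now isobutyl and not hydride, the product should be A9, the C1' epimer of 16.
- All bonds to C1' would be made after ring closure, next to the quaternary C10, and the sequence is longer.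

Key step: step 8

Remark: the stereodescriptors of the SMILES are taken at face value, (1'S,1R,4R,5S,7S,10R). This places the decalin in the series enantiomeric to the common plant eudesmanes, hence (S)-limonene, and makes the C4 hydroxyl axial and cis to C14.

## Steps

Step 1
Reactants: 1 (S)-(−)-limonene
Product: 2 (4S)-limonene 1,2-oxide (both epoxide diastereomers)
Conditions: mCPBA (1.0 equiv), NaHCO3, CH2Cl2, 0 °C
Reagents that add atoms: 3-chloroperoxybenzoic acid, OOC(=O)c1cccc(Cl)c1
Why: Prilezhaev epoxidation; the trisubstituted ring alkene is more electron-rich than the isopropenyl group and takes up the single equivalent of peracid. Both epoxide diastereomers are cleaved alike in step 2, and the stereocentre (future C7) is not touched.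

Step 2
Reactants: 2 (4S)-limonene 1,2-oxide
Product: 3 (3S)-6-oxo-3-(prop-1-en-2-yl)heptanal
Conditions: H5IO6 (1.2 equiv), THF/H2O, 0 °C → rt
Reagents that add atoms: water, O
Why: Acidic periodate opens the epoxide to the diol and cleaves it in the same flask (Malaprade-type glycol cleavage), giving two differentiated carbonyl termini. The stereocentre is β to the aldehyde and cannot epimerise.

Step 3
Reactants: 3 (3S)-6-oxo-3-(prop-1-en-2-yl)heptanal
Product: 4 (2E,5S)-2-methyl-8-oxo-5-(prop-1-en-2-yl)non-2-enal
Conditions: Ph3P=C(Me)CHO (1.1 equiv), toluene, 80 °C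
Reagents that add atoms: 2-(triphenylphosphoranylidene)propanal, CC(C=O)=P(c1ccccc1)(c1ccccc1)c1ccccc1
Why: Wittig reaction of a stabilised ylide, which reacts with the aldehyde and leaves the methyl ketone alone. Such α-branched stabilised ylides give the E enal, which puts C6 trans to C3 as the later s-cis diene requires.

Step 4
Reactants: 4 (2E,5S)-2-methyl-8-oxo-5-(prop-1-en-2-yl)non-2-enal
Product: 5 (5S,7E)-8-methyl-5-(prop-1-en-2-yl)deca-7,9-dien-2-one
Conditions: Ph3PCH3Br (1.05 equiv), n-BuLi (1.0 equiv), THF, 0 °C; then 4, −78 → 0 °C
Reagents that add atoms: methyltriphenylphosphonium bromide, C[P+](c1ccccc1)(c1ccccc1)c1ccccc1.[Br-]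
Why: Wittig methylenation; one equivalent of the non-stabilised ylide at low temperature reacts with the aldehyde much faster than with the ketone. The E geometry of C4=C5 is not affected.

Step 5
Reactants: 5 (5S,7E)-8-methyl-5-(prop-1-en-2-yl)deca-7,9-dien-2-one
Product: 7 (3E,6S)-3-methyl-6-(prop-1-en-2-yl)deca-1,3-dien-9-yne, via enol phosphate 6 (not isolated)
Conditions: LDA (1.1 equiv), THF, −78 °C; ClP(O)(OEt)2, −78 °C → rt; LDA (2.3 equiv), −78 °C → rt; H2O
Reagents that add atoms: none
Why: Kinetic enolisation at the methyl group, O-phosphorylation and base-induced elimination of the enol phosphate make up the standard conversion of a methyl ketone into a terminal alkyne. The former methyl carbon becomes C1, the former carbonyl carbon becomes C10, and the alkenes are inert to LDA.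

Step 6
Reactants: 7 (3E,6S)-3-methyl-6-(prop-1-en-2-yl)deca-1,3-dien-9-yne; 8 isovaleryl chloride
Product: 10 (5E,9S,11E)-2,6,12-trimethyl-9-(prop-1-en-2-yl)tetradeca-5,11,13-trien-4-one, via alkenylalane 9 (not isolated)
Conditions: AlMe3 (2.5 equiv), Cp2ZrCl2 (0.25 equiv), CH2Cl2, 0 °C → rt; volatiles removed in vacuo; 8, ZnCl2, Pd(PPh3)4 (5 mol %), THF, 0 °C → rt
Reagents that add atoms: trimethylaluminium, C[Al](C)C
Why: Negishi carboalumination adds methyl (C14) and aluminium syn across the terminal alkyne with methyl on the internal carbon. Palladium-catalysed acylation of the alkenyl metal then proceeds with retention, so C1' ends cis to C14 (E). The alkenes and the diene react far more slowly than the alkyne with AlMe3 and Cp2ZrCl2.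

Step 7
Reactants: 10 (5E,9S,11E)-2,6,12-trimethyl-9-(prop-1-en-2-yl)tetradeca-5,11,13-trien-4-one; 11 1,3,5-trimethoxybenzene
Product: 13 (5E,9S,11E)-2,6,12-trimethyl-9-(prop-1-en-2-yl)-4-(2,4,6-trimethoxyphenyl)tetradeca-5,11,13-trien-4-ol (both carbinol epimers), via aryllithium 12 (not isolated)
Conditions: 11, n-BuLi, THF, 0 °C → rt; then 10, −78 °C; aq NaHCO3; used without chromatography on acidic media
Reagents that add atoms: none
Why: Directed ortho-lithiation between two methoxy groups, followed by 1,2-addition of the aryllithium to an enone whose β,β-disubstitution disfavours 1,4-addition. The new carbinol centre forms as a mixture, which does not matter because it is ionised in step 8.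

Step 8
Reactants: 13 (5E,9S,11E)-2,6,12-trimethyl-9-(prop-1-en-2-yl)-4-(2,4,6-trimethoxyphenyl)tetradeca-5,11,13-trien-4-ol
Product: 16 2-[(1S)-1-[(1R,5R,7S,10R)-eudesma-3,11-dien-1-yl]-3-methylbutyl]-1,3,5-trimethoxybenzene, via allyl cation 14 (not isolated), via benzylic cation 15 (not isolated)
Conditions: TFA (3 equiv), CH2Cl2/HFIP 4:1 (0.003 M), −20 → 0 °C; then Et3SiH (5 equiv), −40 °C
Reagents that add atoms: none
Why: Proposed new method: TFA ionises only the doubly activated (benzylic and allylic) tertiary carbinol, so that both epimers of 13 give one aryl-stabilised allyl cation 14 with its charge shared between C1' and C10; the closest known reaction types are the ionic Diels–Alder reaction of allyl cations made from allylic alcohols, known in intramolecular form for decalins, and the ionic hydrogenation of benzylic cations with Et3SiH and TFA, and what is new is an aryl-stabilised, fully substituted allyl cation as dienophile and the hydride finish in the same flask. The C1=C10 bond of 14 is the 2π partner and the diene C2=C3–C4=C5 the 4π partner of a type 1 intramolecular [4+2] cycloaddition that should be strongly asynchronous, with C5–C10 bonding ahead of C1–C2 bonding, and it is driven by the exchange of two π bonds for two σ bonds while the charge stays on an arene-stabilised carbon in 15. Ring B closes by 6-exo attack of C5 on C10 through a chair-like C6–C9 tether, and ring A closes by attack of C1 on C2, exo to the C1=C1' bond and endo to the C2–C3–C4 allyl unit. C10 and C5 are controlled by C7: the isopropenyl group sits equatorially in the chair tether, C14 sits axially, and the cationic C1' substituent lies endo under the diene with the tether anti, which gives the trans ring fusion. C1 is controlled by the E geometry of C1=C10, which is carried over suprafacially and puts C1' cis to C14, that is equatorial, and a stepwise closure or a loss and return of H1 (protonation anti to C14) leads to the same equatorial bond. C1' is controlled by A1,3 strain in 15: H1 must lie in the plane of the cation next to an ortho methoxy group, C10 and C2 then cover the two faces, and Et3SiH comes from the C2 side, anti to the quaternary C10, to give 1'S, so that carbinol epimers and any styrene formed by proton loss are funnelled into one configuration. The step needs chemoselectivity for the diene: both ortho positions are blocked (no indene), the phenols are methylated (no chromene), the [4+3] mode would leave the charge on unstabilised C1, attack by the isopropenyl group would give an unstabilised tertiary cation and should be reversible, high dilution holds back arene alkylation between molecules, and the silane is added only after cyclisation because it would otherwise reduce 14.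

Step 9
Reactants: 16 2-[(1S)-1-[(1R,5R,7S,10R)-eudesma-3,11-dien-1-yl]-3-methylbutyl]-1,3,5-trimethoxybenzene
Product: 17 1,3-dibromo-5-[(1S)-1-[(1R,3S,4S,5S,7S,10R)-3,12-dibromo-4,11-dihydroxyeudesman-1-yl]-3-methylbutyl]-2,4,6-trimethoxybenzene (C11 epimers)
Conditions: NBS (4.4 equiv), acetone/H2O 4:1, 0 °C, dark
Reagents that add atoms: N-bromosuccinimide, O=C1CCC(=O)N1Br; water, O
Why: Electrophilic aromatic bromination fills both free arene positions, and bromohydrin formation takes place at both alkenes. At C3=C4 the bromonium ion forms on the face opposite to C14, and water opens it at the tertiary C4 from the C14 face, the Markovnikov and trans-diaxial (Fürst–Plattner) mode at once, which sets the axial 4-OH. The isopropenyl group gives the tertiary C11 alcohol, whose new stereocentre disappears in step 10.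

Step 10
Reactants: 17 the tetrabromide bis-bromohydrin
Product: 19 1,3-dibromo-5-[(1S)-1-[(1R,4R,5S,7S,10R)-4,11-dihydroxyeudesman-1-yl]-3-methylbutyl]-2,4,6-trimethoxybenzene, via bis-epoxide 18 (not isolated)
Conditions: LiBHEt3 (8 equiv), THF, 0 °C → rt; aq NaOH
Reagents that add atoms: none
Why: The borohydride deprotonates the bromohydrins, which close to epoxides, and then opens each epoxide by SN2 attack at the less substituted carbon (C3 from the open face in a diaxial opening, and C12). Both C–O bonds and the C4 configuration are kept, and aryl bromides flanked by two methoxy groups are inert under these conditions.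

Step 11
Reactants: 19 the dibromo diol
Product: 21 5-[(1S)-1-[(1R,4R,5S,7S,10R)-4,11-dihydroxyeudesman-1-yl]-3-methylbutyl]-2,4,6-trimethoxybenzene-1,3-dicarbaldehyde, via tetralithio species 20 (not isolated)
Conditions: n-BuLi (6 equiv), THF, −78 °C; DMF (excess), −78 → 0 °C; H2O
Reagents that add atoms: N,N-dimethylformamide, CN(C)C=O
Why: The two alcohols are deprotonated first; twofold bromine–lithium exchange is then favoured because each aryllithium site is chelated by two ortho methoxy groups. Formylation with DMF follows, and the hemiaminal alkoxides collapse on work-up.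

Step 12
Reactants: 21 the trimethyl ether dialdehyde
Product: 22 5-[(1S)-1-[(1R,4R,5S,7S,10R)-4,11-dihydroxyeudesman-1-yl]-3-methylbutyl]-2,4,6-trihydroxybenzene-1,3-dicarbaldehyde (CNP0409870.4)
Conditions: NaSEt (10 equiv), DMF, 120 °C; then 1 M HCl, 0 °C
Reagents that add atoms: none
Why: Nucleophilic (SN2) demethylation of aryl methyl ethers by thiolate; every methoxy group is ortho to a formyl group, so each phenoxide is a good leaving group. The medium is basic, so the tertiary alcohols are not ionised and no stereocentre is at risk.

## Compound list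

1 | (S)-(−)-limonene | CC1=CC[C@H](CC1)C(C)=C | starting material
2 | (4S)-limonene 1,2-oxide (epoxide diastereomers) | CC12OC1C[C@H](CC2)C(C)=C | intermediate
3 | (3S)-6-oxo-3-(prop-1-en-2-yl)heptanal | CC(=O)CC[C@@H](CC=O)C(C)=C | intermediate
4 | (2E,5S)-2-methyl-8-oxo-5-(prop-1-en-2-yl)non-2-enal | CC(=O)CC[C@@H](C/C=C(\C)C=O)C(C)=C | intermediate
5 | (5S,7E)-8-methyl-5-(prop-1-en-2-yl)deca-7,9-dien-2-one | CC(=O)CC[C@@H](C/C=C(\C)C=C)C(C)=C | intermediate
6 | diethyl (5S,7E)-8-methyl-5-(prop-1-en-2-yl)deca-1,7,9-trien-2-yl phosphate | C=C(CC[C@@H](C/C=C(\C)C=C)C(C)=C)OP(=O)(OCC)OCC | intermediate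
7 | (3E,6S)-3-methyl-6-(prop-1-en-2-yl)deca-1,3-dien-9-yne | C#CCC[C@@H](C/C=C(\C)C=C)C(C)=C | intermediate
8 | isovaleryl chloride (3-methylbutanoyl chloride) | CC(C)CC(=O)Cl | starting material
9 | [(1E,5S,7E)-2,8-dimethyl-5-(prop-1-en-2-yl)deca-1,7,9-trien-1-yl]dimethylalane | C[Al](C)/C=C(\C)CC[C@@H](C/C=C(\C)C=C)C(C)=C | intermediate
10 | (5E,9S,11E)-2,6,12-trimethyl-9-(prop-1-en-2-yl)tetradeca-5,11,13-trien-4-one | CC(C)CC(=O)/C=C(\C)CC[C@@H](C/C=C(\C)C=C)C(C)=C | intermediate
11 | 1,3,5-trimethoxybenzene | COc1cc(OC)cc(OC)c1 | starting material
12 | 2,4,6-trimethoxyphenyllithium | [Li]c1c(OC)cc(OC)cc1OC | intermediate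
13 | (5E,9S,11E)-2,6,12-trimethyl-9-(prop-1-en-2-yl)-4-(2,4,6-trimethoxyphenyl)tetradeca-5,11,13-trien-4-ol (carbinol epimers) | CC(C)CC(O)(c1c(OC)cc(OC)cc1OC)/C=C(\C)CC[C@@H](C/C=C(\C)C=C)C(C)=C | intermediate
14 | aryl-stabilised allyl cation (charge on C1' and C10) | CC(C)C[C+](c1c(OC)cc(OC)cc1OC)/C=C(\C)CC[C@@H](C/C=C(\C)C=C)C(C)=C | intermediate
15 | benzylic C1' cation of the closed trans-decalin | CC(C)C[C+](c1c(OC)cc(OC)cc1OC)[C@H]1CC=C(C)[C@H]2C[C@@H](C(C)=C)CC[C@]12C | intermediate
16 | 2-[(1S)-1-[(1R,5R,7S,10R)-eudesma-3,11-dien-1-yl]-3-methylbutyl]-1,3,5-trimethoxybenzene | CC(C)C[C@H](c1c(OC)cc(OC)cc1OC)[C@H]1CC=C(C)[C@H]2C[C@@H](C(C)=C)CC[C@]12C | intermediate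
17 | 1,3-dibromo-5-[(1S)-1-[(1R,3S,4S,5S,7S,10R)-3,12-dibromo-4,11-dihydroxyeudesman-1-yl]-3-methylbutyl]-2,4,6-trimethoxybenzene (C11 epimers) | CC(C)C[C@H](c1c(OC)c(Br)c(OC)c(Br)c1OC)[C@H]1C[C@H](Br)[C@@](C)(O)[C@H]2C[C@@H](C(C)(O)CBr)CC[C@]12C | intermediate
18 | 3,4:11,12-bis-epoxide of the dibromoarene (3R,4S, ring oxirane oxygen cis to C14, C11 epimers) | CC(C)C[C@H](c1c(OC)c(Br)c(OC)c(Br)c1OC)[C@H]1C[C@H]3O[C@@]3(C)[C@H]2C[C@@H](C4(C)CO4)CC[C@]12C | intermediate
19 | 1,3-dibromo-5-[(1S)-1-[(1R,4R,5S,7S,10R)-4,11-dihydroxyeudesman-1-yl]-3-methylbutyl]-2,4,6-trimethoxybenzene | CC(C)C[C@H](c1c(OC)c(Br)c(OC)c(Br)c1OC)[C@H]1CC[C@@](C)(O)[C@H]2C[C@@H](C(C)(C)O)CC[C@]12C | intermediate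
20 | dilithioarene dilithium dialkoxide derived from 19 | CC(C)C[C@H](c1c(OC)c([Li])c(OC)c([Li])c1OC)[C@H]1CC[C@@](C)(O[Li])[C@H]2C[C@@H](C(C)(C)O[Li])CC[C@]12C | intermediate
21 | 5-[(1S)-1-[(1R,4R,5S,7S,10R)-4,11-dihydroxyeudesman-1-yl]-3-methylbutyl]-2,4,6-trimethoxybenzene-1,3-dicarbaldehyde | CC(C)C[C@H](c1c(OC)c(C=O)c(OC)c(C=O)c1OC)[C@H]1CC[C@@](C)(O)[C@H]2C[C@@H](C(C)(C)O)CC[C@]12C | intermediate
22 | 5-[(1S)-1-[(1R,4R,5S,7S,10R)-4,11-dihydroxyeudesman-1-yl]-3-methylbutyl]-2,4,6-trihydroxybenzene-1,3-dicarbaldehyde (CNP0409870.4) | CC(C)C[C@H](c1c(O)c(C=O)c(O)c(C=O)c1O)[C@H]1CC[C@@](C)(O)[C@H]2C[C@@H](C(C)(C)O)CC[C@]12C | target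

## Step count and least certain steps

Total step count: 12. Longest linear sequence: 12 steps (1 → 22); 8 and 11 are bought.

**Step 8 (key step, proposed new method).**
- The stabilised cation 14 may be too weak an electrophile at its tertiary terminus C10. Several processes could then compete with the cycloaddition:
  - proton loss to conjugated trienes;
  - slow arene alkylation between molecules;
  - ring closure by the isopropenyl group;
  - leakage through the exo, cis-fused transition state.
- Reversible capture at C10 may scramble the C1=C10 geometry, and a twisted arene in 15 may erode the facial selectivity of the hydride transfer.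
- The fallback uses known chemistry, sets out from 10 and comes back at 16.
  - The enone 10 undergoes a Lewis acid promoted intramolecular Diels–Alder reaction (MeAlCl2, CH2Cl2, −78 → −20 °C, endo, trans-fused) to the bicyclic isobutyl ketone F1.
  - The aryllithium 12, premixed with CeCl3 (THF, −78 °C), adds to it to give the tertiary benzylic carbinol F2.
  - Et3SiH and TFA (CH2Cl2, −40 °C) reduce F2 through the same cation 15 to 16.

**Step 9.**
- Capture of the bromonium ion at C4 takes place syn-axial to C14 and may be slow. Loss of a proton to an allylic bromide, or attack on the other face, could then compete. Running four brominations in one flask also leaves little room for adjustment.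
- The fallback sets out from 16 and comes back at 19.
  - Oxymercuration–demercuration (Hg(OAc)2, THF/H2O, then NaBH4, NaOH) hydrates both alkenes by reversible anti addition without a proton-loss channel, and gives the bromine-free diol F3.
  - Any aryl–mercury bond formed on the arene is reduced back to C–H in the same NaBH4 treatment.
  - The arene alone is then brominated (NBS, 2.1 equiv, MeCN, 0 °C) to 19.

**Step 11.**
- The second bromine–lithium exchange has to occur on a species that already carries three negative charges. Aggregation, poor solubility and protonation on quenching could lead to incomplete formylation, and butyl bromide could alkylate the aryllithium.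
- The fallback sets out from 19 and comes back at 21.
  - Twofold Suzuki–Miyaura vinylation (potassium vinyltrifluoroborate, Pd(OAc)2, SPhos, K3PO4, THF/H2O, 70 °C), which tolerates the free alcohols, gives the divinylarene F4.
  - Lemieux–Johnson cleavage (OsO4 cat., NaIO4, 2,6-lutidine, dioxane/H2O) gives 21.

**Step 12.**
- Negative charge builds up with each methyl group removed, so the third demethylation may stall. Thiolate may also displace a methoxy group at the ring carbon of the doubly formyl-activated arene.
- The fallback changes the phenol protection, sets out from 10 and comes back at 22.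
  - Commercial 1,3,5-tris(benzyloxy)benzene is brominated (NBS) to 2-bromo-1,3,5-tris(benzyloxy)benzene F5.
  - Bromine–lithium exchange (n-BuLi, −78 °C) and addition to 10 give the carbinol F6.
  - The conditions of steps 8 to 11 then lead in turn to the cyclised tribenzyl ether F7, the tetrabromide F8, the dibromo diol F9 and the dialdehyde F10.
  - Neutral hydrogenolysis (H2, Pd/C, EtOAc, rt) frees the three phenols to give 22.

## Further compounds

F1 | step 8 | 1-(eudesma-3,11-dien-1-yl)-3-methylbutan-1-one, ring stereocentres as in 16 | CC(C)CC(=O)[C@H]1CC=C(C)[C@H]2C[C@@H](C(C)=C)CC[C@]12C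
F2 | step 8 | 1-(eudesma-3,11-dien-1-yl)-3-methyl-1-(2,4,6-trimethoxyphenyl)butan-1-ol, ring stereocentres as in 16, carbinol epimers | CC(C)CC(O)(c1c(OC)cc(OC)cc1OC)[C@H]1CC=C(C)[C@H]2C[C@@H](C(C)=C)CC[C@]12C
F3 | step 9 | 2-[(1S)-1-[(1R,4R,5S,7S,10R)-4,11-dihydroxyeudesman-1-yl]-3-methylbutyl]-1,3,5-trimethoxybenzene | CC(C)C[C@H](c1c(OC)cc(OC)cc1OC)[C@H]1CC[C@@](C)(O)[C@H]2C[C@@H](C(C)(C)O)CC[C@]12C
F4 | step 11 | 3,5-divinyl analogue of 19 | CC(C)C[C@H](c1c(OC)c(C=C)c(OC)c(C=C)c1OC)[C@H]1CC[C@@](C)(O)[C@H]2C[C@@H](C(C)(C)O)CC[C@]12C
F5 | step 12 | 2-bromo-1,3,5-tris(benzyloxy)benzene | Brc1c(OCc2ccccc2)cc(OCc2ccccc2)cc1OCc1ccccc1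
F6 | step 12 | tribenzyl analogue of 13 | CC(C)CC(O)(c1c(OCc2ccccc2)cc(OCc2ccccc2)cc1OCc1ccccc1)/C=C(\C)CC[C@@H](C/C=C(\C)C=C)C(C)=C
F7 | step 12 | tribenzyl analogue of 16 | CC(C)C[C@H](c1c(OCc2ccccc2)cc(OCc2ccccc2)cc1OCc1ccccc1)[C@H]1CC=C(C)[C@H]2C[C@@H](C(C)=C)CC[C@]12C
F8 | step 12 | tribenzyl analogue of 17 | CC(C)C[C@H](c1c(OCc2ccccc2)c(Br)c(OCc2ccccc2)c(Br)c1OCc1ccccc1)[C@H]1C[C@H](Br)[C@@](C)(O)[C@H]2C[C@@H](C(C)(O)CBr)CC[C@]12C
F9 | step 12 | tribenzyl analogue of 19 | CC(C)C[C@H](c1c(OCc2ccccc2)c(Br)c(OCc2ccccc2)c(Br)c1OCc1ccccc1)[C@H]1CC[C@@](C)(O)[C@H]2C[C@@H](C(C)(C)O)CC[C@]12C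
F10 | step 12 | tribenzyl analogue of 21 | CC(C)C[C@H](c1c(OCc2ccccc2)c(C=O)c(OCc2ccccc2)c(C=O)c1OCc1ccccc1)[C@H]1CC[C@@](C)(O)[C@H]2C[C@@H](C(C)(C)O)CC[C@]12C
A1 | alternative 1 | 3,5-diformyl-2,4-dihydroxy-6-(3-methylbutylidene)cyclohexa-2,4-dien-1-one (o-quinone methide) | CC(C)CC=C1C(=O)C(C=O)=C(O)C(C=O)=C1O
A2 | alternative 1 | 2-(trimethylsilyloxy)eudesm-1-ene-4,11-diol, configuration as in 22 | C1=C(O[Si](C)(C)C)C[C@@](C)(O)[C@H]2C[C@@H](C(C)(C)O)CC[C@]12C
A3 | alternative 1 | 2-oxo derivative of 22, C1' and C1 not controlled | CC(C)CC(c1c(O)c(C=O)c(O)c(C=O)c1O)C1C(=O)C[C@@](C)(O)[C@H]2C[C@@H](C(C)(C)O)CC[C@]12C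
A4 | alternative 2 | (1(10)E,4E,7S)-germacra-1(10),4-dien-11-ol | C/C1=C\CC/C(C)=C/C[C@@H](C(C)(C)O)CC1
A5 | alternative 2 | C4 epimer of 22 (equatorial 4-OH) | CC(C)C[C@H](c1c(O)c(C=O)c(O)c(C=O)c1O)[C@H]1CC[C@](C)(O)[C@H]2C[C@@H](C(C)(C)O)CC[C@]12C
A6 | alternative 3 | (2E,6S,8E)-3,9-dimethyl-6-(prop-1-en-2-yl)undeca-2,8,10-trienal | O=C/C=C(\C)CC[C@@H](C/C=C(\C)C=C)C(C)=C
A7 | alternative 3 | eudesma-3,11-diene-1-carbaldehyde, ring stereocentres as in 16 | O=C[C@H]1CC=C(C)[C@H]2C[C@@H](C(C)=C)CC[C@]12C
A8 | alternative 3 | (eudesma-3,11-dien-1-yl)(2,4,6-trimethoxyphenyl)methanol, carbinol epimers | OC(c1c(OC)cc(OC)cc1OC)[C@H]1CC=C(C)[C@H]2C[C@@H](C(C)=C)CC[C@]12C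
A9 | alternative 3 | C1' epimer (1'R) of 16 | CC(C)C[C@@H](c1c(OC)cc(OC)cc1OC)[C@H]1CC=C(C)[C@H]2C[C@@H](C(C)=C)CC[C@]12C
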